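## Retrosynthetic overview

1. Feature: in ring C, C2 is bonded to O1 and to C1' of the 2',4'-dioxygenated ring B. It stands 1,6 to C3 along C3–C4–C4a–C8a–O1–C2, so as a CH2 it offers two enantiotopic, strongly hydridic C–H bonds to a carbene centre at C3.
2. Key disconnection C2–C3: the (2S)-flavanone, with its three phenols as TBS ethers, goes back to an open α-diazoketone on ring A whose O1 already carries the ring B benzyl group. A chiral dirhodium-catalysed C–H insertion closes ring C and sets C2 in one event.
3. The diazoketone comes from the methyl ketone by trifluoroacetylation and diazo transfer. The O1–C2 bond comes from a Mitsunobu coupling of a ring A phenol with a ring B benzyl alcohol.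
4. Ring A piece: phloroacetophenone, C-prenylation (future C8), selective bis-silylation. Ring B piece: 4-hydroxy-2-methoxybenzaldehyde, O-prenylation, aromatic Claisen rearrangement (1,1-dimethylallyl at C5'), silylation, reduction.
5. Ring order: rings A and B are bought as arenes, and ring C is the only ring made, in the second-to-last step. A buffered fluoride desilylation ends the route.

Key step: step 10

Assumption: the absolute sense of induction of Rh2(PTTL)4 on this substrate cannot be predicted with certainty. The enantiomer of this catalyst is chosen so that chiral HPLC and CD analysis of the key-step product point to 2S.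

## Route

Step 1
Reactants: 1 2',4',6'-trihydroxyacetophenone; 2 prenyl bromide
Product: 3 1-[2,4,6-trihydroxy-3-(3-methylbut-2-enyl)phenyl]ethanone
Conditions: KOH (1 equiv), H2O, 0 °C to rt, 2 (0.9 equiv) added slowly
Reagents that add atoms: prenyl bromide (compound 2), CC(C)=CCBr
Why: C-alkylation of an ambident phloroglucinol phenoxide (SN2 at the allylic bromide): in water the oxygen atoms are tied up by hydrogen bonding so the electron-rich ring carbon attacks, the two open ring positions are equivalent so a single mono-C-prenyl isomer results, and a deficit of 2 limits double prenylation.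

Step 2
Reactants: 3 1-[2,4,6-trihydroxy-3-(3-methylbut-2-enyl)phenyl]ethanone
Product: 4 1-[4,6-bis(tert-butyldimethylsilyloxy)-2-hydroxy-3-(3-methylbut-2-enyl)phenyl]ethanone
Conditions: TBSCl (2.05 equiv), imidazole, CH2Cl2–DMF, 0 °C to rt
Reagents that add atoms: TBSCl, CC(C)(C)[Si](C)(C)Cl
Why: Sterically and hydrogen-bond controlled O-silylation: the unchelated para OH and the ortho OH next to a ring hydrogen are silylated, whereas the OH wedged between the acetyl and prenyl groups stays locked in its hydrogen bond to C=O and is too crowded for TBSCl, which leaves free exactly the oxygen that becomes O1.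

Step 3
Reactants: 5 4-hydroxy-2-methoxybenzaldehyde; 2 prenyl bromide
Product: 6 2-methoxy-4-(3-methylbut-2-enyloxy)benzaldehyde
Conditions: K2CO3, acetone, reflux
Reagents that add atoms: prenyl bromide (compound 2), CC(C)=CCBr
Why: Williamson ether synthesis: the acidic para-formyl phenoxide reacts at oxygen in a polar aprotic medium by clean SN2 displacement on the primary allylic bromide.

Step 4
Reactants: 6 2-methoxy-4-(3-methylbut-2-enyloxy)benzaldehyde
Product: 8 4-hydroxy-2-methoxy-5-(2-methylbut-3-en-2-yl)benzaldehyde, via ortho-dienone 7 (not isolated)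
Conditions: EtOH–H2O (4:1), degassed, sealed tube, 130 °C
Reagents that add atoms: none
Why: Aromatic Claisen rearrangement: the [3,3] shift inverts the allyl unit so that the O-prenyl group arrives on carbon as the 1,1-dimethylallyl group, the new quaternary carbon goes to the open C5 rather than to C3 crowded between two oxygen substituents, tautomerisation of 7 restores the arene, and the protic medium accelerates the polar transition state so that a temperature below the range of prenyl loss and abnormal Claisen isomerisation suffices.

Step 5
Reactants: 8 4-hydroxy-2-methoxy-5-(2-methylbut-3-en-2-yl)benzaldehyde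
Product: 9 4-(tert-butyldimethylsilyloxy)-2-methoxy-5-(2-methylbut-3-en-2-yl)benzaldehyde
Conditions: TBSCl, imidazole, DMAP (cat.), DMF, rt to 40 °C
Reagents that add atoms: TBSCl, CC(C)(C)[Si](C)(C)Cl
Why: Imidazole-promoted silylation: the phenol is acidified by the para formyl group and still reacts although it is flanked by the tertiary alkyl group, and that neighbour later shields the silyl ether.

Step 6
Reactants: 9 4-(tert-butyldimethylsilyloxy)-2-methoxy-5-(2-methylbut-3-en-2-yl)benzaldehyde
Product: 10 [4-(tert-butyldimethylsilyloxy)-2-methoxy-5-(2-methylbut-3-en-2-yl)phenyl]methanol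
Conditions: NaBH4, THF–MeOH, 0 °C, short reaction time; Et3N-washed silica
Reagents that add atoms: none
Why: Borohydride 1,2-reduction of an aromatic aldehyde: hydride addition is fast at 0 °C, the isolated alkene is inert and the hindered aryl silyl ether outlasts the short exposure to methanol.

Step 7
Reactants: 4 1-[4,6-bis(tert-butyldimethylsilyloxy)-2-hydroxy-3-(3-methylbut-2-enyl)phenyl]ethanone; 10 [4-(tert-butyldimethylsilyloxy)-2-methoxy-5-(2-methylbut-3-en-2-yl)phenyl]methanol
Product: 11 1-[2-{[4-(tert-butyldimethylsilyloxy)-2-methoxy-5-(2-methylbut-3-en-2-yl)phenyl]methoxy}-4,6-bis(tert-butyldimethylsilyloxy)-3-(3-methylbut-2-enyl)phenyl]ethanone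
Conditions: PPh3, DIAD, THF (concentrated), 0 °C to rt; Et3N-washed silica
Reagents that add atoms: none
Why: Mitsunobu etherification: the primary benzylic alcohol is activated as its oxyphosphonium ion and displaced by the phenol of 4, which is acidic enough for the betaine, under neutral conditions that spare the aryl silyl ethers and avoid an isolated 2,4-dioxygenated benzyl halide, which would be too labile to handle.

Step 8
Reactants: 11 the ring A/ring B benzyl ether methyl ketone
Product: 13 4,4,4-trifluoro-1-aryl-butane-1,3-dione derived from 11 (aryl = the fully substituted ring A of 11; used crude), via lithium enolate 12 (not isolated)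
Conditions: LiHMDS (1.1 equiv), THF, −78 °C; CF3CO2CH2CF3 (1.2 equiv), −78 °C; AcOH quench
Reagents that add atoms: 2,2,2-trifluoroethyl trifluoroacetate, O=C(OCC(F)(F)F)C(F)(F)F; LiHMDS, [Li+].C[Si](C)(C)[N-][Si](C)(C)C (lithium of 12)
Why: Crossed Claisen condensation: the acetyl CH3 is the only enolisable position, its kinetic lithium enolate is C-acylated at once by the activated trifluoroacetate ester at −78 °C, cold enough to hold back silyl migration from the neighbouring aryl oxygen, and this activates the methyl ketone for diazo transfer.

Step 9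
Reactants: 13 the trifluoroacetylated ketone
Product: 14 2-diazo-1-[2-{[4-(tert-butyldimethylsilyloxy)-2-methoxy-5-(2-methylbut-3-en-2-yl)phenyl]methoxy}-4,6-bis(tert-butyldimethylsilyloxy)-3-(3-methylbut-2-enyl)phenyl]ethanone
Conditions: 4-acetamidobenzenesulfonyl azide (1.5 equiv), Et3N (1.5 equiv), H2O (1 equiv), MeCN, rt; Et3N-washed silica
Reagents that add atoms: 4-acetamidobenzenesulfonyl azide, CC(=O)Nc1ccc(cc1)S(=O)(=O)N=[N+]=[N-]
Why: Detrifluoroacetylative (Regitz-type) diazo transfer: the triethylammonium enolate of 13 adds to the terminal nitrogen of the sulfonyl azide and the triazoline formed collapses with passage of the trifluoroacetyl group to the sulfonamide nitrogen, which leaves the terminal diazoketone under conditions mild enough for the silyl and benzyl ethers.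

Step 10
Reactants: 14 the diazoketone
Product: 15 (2S)-5,7-bis(tert-butyldimethylsilyloxy)-2-[4-(tert-butyldimethylsilyloxy)-2-methoxy-5-(2-methylbut-3-en-2-yl)phenyl]-8-(3-methylbut-2-enyl)chroman-4-one
Conditions: Rh2(PTTL)4 (2 mol %, antipode giving (2S)-15), 4 Å MS, toluene, 0 °C, 14 added by syringe pump (final ca. 5 mM)
Reagents that add atoms: none
Why: Rh2(PTTL)4 takes up the diazo carbon of 14 and loses N2 to give an electrophilic divalent rhodium carbenoid at C3, which engages one C–H bond of the O1–CH2–ring B group in a concerted but asynchronous, hydride-transfer-like three-centre transition state that makes C2–C3 and C3–H and releases the catalyst. The closest known reaction type is the enantioselective intramolecular C–H insertion of ortho-alkoxyaryl diazoketones to 2-substituted chroman-4-ones under chiral dirhodium tetracarboxylates. Ring C closes in the 1,6 insertion mode through a chair-like six-membered array C3–C4–C4a–C8a–O1–C2, the usual 1,5 mode being shut off because the fifth atom is O1 and bears no hydrogen. C2 is set by the catalyst alone: the two benzylic hydrogens are enantiotopic, insertion goes with retention at carbon, and the phthalimide walls of the tert-leucinate ligands should admit only the array that holds ring B pseudo-equatorial on one face of the carbenoid, which decides which hydrogen is replaced. The step needs chemoselectivity for C–H insertion over attack on the O1 lone pair (oxonium ylide, then Stevens 1,2-benzyl shift), over attack on the C5 silyl ether oxygen and over bimolecular cyclopropanation or carbene dimerisation. The substrate helps because the C–H bonds are doubly activated (α-oxygen plus 2',4'-dioxygenated aryl), O1 is a poor donor (conjugated to the ring A ketone and flanked by the C8 prenyl group), the silyl ethers carry no α-oxy C–H and little nucleophilicity, the C8 prenyl group is meta to the acyl carbon and the C5' dimethylallyl group lies on the far edge of ring B so that neither alkene can reach C3 within the molecule, while the non-polar solvent, low temperature and slow addition at high dilution work against the zwitterionic and the bimolecular paths.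

Step 11
Reactants: 15 the (2S)-tris-TBS flavanone
Product: 16 (2S)-5,7-dihydroxy-2-[4-hydroxy-2-methoxy-5-(2-methylbut-3-en-2-yl)phenyl]-8-(3-methylbut-2-enyl)chroman-4-one (CNP0308136.1)
Conditions: HF·pyridine, extra pyridine, THF, 0 °C to rt; pH 7 phosphate buffer work-up
Reagents that add atoms: none
Why: Fluoride-mediated cleavage of aryl silyl ethers driven by the strong Si–F bond: the pyridine-buffered medium is neither basic enough to open ring C by retro-oxa-Michael reaction (which would scramble C2) nor acidic enough to add the phenols to the prenyl or dimethylallyl alkenes.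

## Compound list

1 | 2',4',6'-trihydroxyacetophenone | CC(=O)c1c(O)cc(O)cc1O | starting material
2 | prenyl bromide (1-bromo-3-methylbut-2-ene) | CC(C)=CCBr | starting material
3 | 1-[2,4,6-trihydroxy-3-(3-methylbut-2-enyl)phenyl]ethanone | CC(=O)c1c(O)cc(O)c(CC=C(C)C)c1O | intermediate
4 | 1-[4,6-bis(tert-butyldimethylsilyloxy)-2-hydroxy-3-(3-methylbut-2-enyl)phenyl]ethanone | CC(=O)c1c(O[Si](C)(C)C(C)(C)C)cc(O[Si](C)(C)C(C)(C)C)c(CC=C(C)C)c1O | intermediate
5 | 4-hydroxy-2-methoxybenzaldehyde | COc1cc(O)ccc1C=O | starting material
6 | 2-methoxy-4-(3-methylbut-2-enyloxy)benzaldehyde | COc1cc(OCC=C(C)C)ccc1C=O | intermediate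
7 | 6-methoxy-3-(2-methylbut-3-en-2-yl)-4-oxocyclohexa-1,5-diene-1-carbaldehyde (racemic ortho-dienone, not isolated) | O=C1C=C(OC)C(C=O)=CC1C(C)(C)C=C | intermediate
8 | 4-hydroxy-2-methoxy-5-(2-methylbut-3-en-2-yl)benzaldehyde | COc1cc(O)c(C(C)(C)C=C)cc1C=O | intermediate
9 | 4-(tert-butyldimethylsilyloxy)-2-methoxy-5-(2-methylbut-3-en-2-yl)benzaldehyde | COc1cc(O[Si](C)(C)C(C)(C)C)c(C(C)(C)C=C)cc1C=O | intermediate
10 | [4-(tert-butyldimethylsilyloxy)-2-methoxy-5-(2-methylbut-3-en-2-yl)phenyl]methanol | COc1cc(O[Si](C)(C)C(C)(C)C)c(C(C)(C)C=C)cc1CO | intermediate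
11 | ring A/ring B benzyl ether methyl ketone | CC(=O)c1c(O[Si](C)(C)C(C)(C)C)cc(O[Si](C)(C)C(C)(C)C)c(CC=C(C)C)c1OCc1cc(C(C)(C)C=C)c(O[Si](C)(C)C(C)(C)C)cc1OC | intermediate
12 | lithium enolate of 11 (not isolated) | [Li+].C=C([O-])c1c(O[Si](C)(C)C(C)(C)C)cc(O[Si](C)(C)C(C)(C)C)c(CC=C(C)C)c1OCc1cc(C(C)(C)C=C)c(O[Si](C)(C)C(C)(C)C)cc1OC | intermediate
13 | 4,4,4-trifluoro-1-aryl-butane-1,3-dione from 11 (drawn as diketone) | O=C(CC(=O)C(F)(F)F)c1c(O[Si](C)(C)C(C)(C)C)cc(O[Si](C)(C)C(C)(C)C)c(CC=C(C)C)c1OCc1cc(C(C)(C)C=C)c(O[Si](C)(C)C(C)(C)C)cc1OC | intermediate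
14 | α-diazoketone, key-step precursor | [N-]=[N+]=CC(=O)c1c(O[Si](C)(C)C(C)(C)C)cc(O[Si](C)(C)C(C)(C)C)c(CC=C(C)C)c1OCc1cc(C(C)(C)C=C)c(O[Si](C)(C)C(C)(C)C)cc1OC | intermediate
15 | (2S)-5,7,4'-tris-TBS ether of the target, key-step product | O=C1C[C@@H](c2cc(C(C)(C)C=C)c(O[Si](C)(C)C(C)(C)C)cc2OC)Oc2c(CC=C(C)C)c(O[Si](C)(C)C(C)(C)C)cc(O[Si](C)(C)C(C)(C)C)c12 | intermediate
16 | (2S)-5,7-dihydroxy-2-[4-hydroxy-2-methoxy-5-(2-methylbut-3-en-2-yl)phenyl]-8-(3-methylbut-2-enyl)chroman-4-one | C=CC(C)(C)c1cc([C@@H]2CC(=O)c3c(O)cc(O)c(CC=C(C)C)c3O2)c(OC)cc1O | target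

## Step count and risks

Total step count: 11. Longest linear sequence: 9 steps (steps 3 to 11, from 5). The ring A branch (steps 1 and 2) joins at step 7.

**Risk 1, step 10.**
- The carbenoid may be captured by the O1 lone pair and the ring B benzyl group may then migrate 1,2.
- The two enantiotopic hydrogens may also be poorly told apart. An acceptor-only carbenoid reacts through an early transition state, or through stepwise hydride transfer and ion-pair collapse.
- The fallback closes ring C at O1–C2 instead and obtains the enantiomer by resolution. It sets out from 4 and 9 and comes back at 15.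
- Double deprotonation of 4 (LiHMDS, 2.2 equiv, THF, −78 °C) and aldol addition to 9 should give the racemic β-hydroxy ketone F1.
- Intramolecular Mitsunobu etherification (PPh3, DIAD, THF, 0 °C) should give the racemic tris-silyl flavanone F2.
- Kinetic resolution follows by asymmetric transfer hydrogenation with RhCl[(R,R)-TsDPEN](Cp*), HCO2H–Et3N, EtOAc, rt, stopped near half conversion.
- The (R,R) series is the one expected to take the 2R ketone faster, so it should reduce the 2R ketone to the cis-(2R,4R)-flavan-4-ol F3. It should leave 15, which is separated by chromatography.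

**Risk 2, step 7.**
- The crowded, hydrogen-bonded phenol may attack slowly. The activated electron-rich benzyl unit would then ionise and be lost to C-alkylation, oligomerisation or capture by the hydrazide.
- The fallback replaces phosphonium activation by a metal-bound benzyl electrophile. It sets out from 10 and comes back at 11.
- Acylation of 10 with methyl chloroformate (pyridine, CH2Cl2, 0 °C) gives the benzyl methyl carbonate F4.
- F4 is heated with 4 and a zerovalent palladium catalyst formed from Pd(η3-C3H5)Cp and DPEphos (toluene, 60–80 °C).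
- Ionisation with loss of CO2 gives an η3-benzylpalladium methoxide. The methoxide deprotonates the phenol, and the phenoxide attacks the benzylic carbon under neutral conditions.

**Risk 3, step 4.**
- The prenyl group may be lost by C–O heterolysis on heating, or part of it may migrate to C3.
- The product may also isomerise further (abnormal Claisen) or cyclise through its phenol onto the new alkene.
- The fallback installs the 1,1-dimethylallyl group by cross-coupling. It sets out from 5 and comes back at 10.
- Bromination ortho to OH and para to OMe (NBS, MeCN, 0 °C) gives 5-bromo-4-hydroxy-2-methoxybenzaldehyde F5.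
- Silylation (TBSCl, imidazole, DMF) gives the bromo silyl ether aldehyde F6.
- NaBH4 reduction gives the bromobenzyl alcohol F7. The aldehyde is removed at this point because it would be allylated by the boron reagent.
- A γ-selective Suzuki–Miyaura coupling with prenylboronic acid pinacol ester then joins the tertiary allyl terminus to C5 and gives 10. Conditions: Pd(OAc)2, a bulky biaryl dialkylphosphine of the type chosen for γ-attack, aqueous K3PO4, THF, 40 °C.

## Further compounds

F1 | step 10 | racemic 1-[4,6-bis(tert-butyldimethylsilyloxy)-2-hydroxy-3-(3-methylbut-2-enyl)phenyl]-3-[4-(tert-butyldimethylsilyloxy)-2-methoxy-5-(2-methylbut-3-en-2-yl)phenyl]-3-hydroxypropan-1-one | O=C(CC(O)c1cc(C(C)(C)C=C)c(O[Si](C)(C)C(C)(C)C)cc1OC)c1c(O[Si](C)(C)C(C)(C)C)cc(O[Si](C)(C)C(C)(C)C)c(CC=C(C)C)c1O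
F2 | step 10 | racemic 5,7,4'-tris-TBS flavanone (racemate of 15) | O=C1CC(c2cc(C(C)(C)C=C)c(O[Si](C)(C)C(C)(C)C)cc2OC)Oc2c(CC=C(C)C)c(O[Si](C)(C)C(C)(C)C)cc(O[Si](C)(C)C(C)(C)C)c12
F3 | step 10 | cis-(2R,4R)-5,7,4'-tris-TBS flavan-4-ol | O[C@@H]1C[C@H](c2cc(C(C)(C)C=C)c(O[Si](C)(C)C(C)(C)C)cc2OC)Oc2c(CC=C(C)C)c(O[Si](C)(C)C(C)(C)C)cc(O[Si](C)(C)C(C)(C)C)c12
F4 | step 7 | [4-(tert-butyldimethylsilyloxy)-2-methoxy-5-(2-methylbut-3-en-2-yl)phenyl]methyl methyl carbonate | COC(=O)OCc1cc(C(C)(C)C=C)c(O[Si](C)(C)C(C)(C)C)cc1OC
F5 | step 4 | 5-bromo-4-hydroxy-2-methoxybenzaldehyde | COc1cc(O)c(Br)cc1C=O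
F6 | step 4 | 5-bromo-4-(tert-butyldimethylsilyloxy)-2-methoxybenzaldehyde | COc1cc(O[Si](C)(C)C(C)(C)C)c(Br)cc1C=O
F7 | step 4 | [5-bromo-4-(tert-butyldimethylsilyloxy)-2-methoxyphenyl]methanol | COc1cc(O[Si](C)(C)C(C)(C)C)c(Br)cc1CO
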